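**Plan**
- Cuts (cyclohexene carbons: C1′ bears coumarin A, C2′=C3′(CH3), C6′ is quaternary): the O–CH3 bond of coumarin A; the C6′–CH(alkenyl) bond; the S–O bond of a sulfonate that links the two halves; the ring bonds C1′–C6′ and C4′–C5′ (Diels–Alder); the aryl–dienyl bond.
- Forward: coumarin A ring (Pechmann), dienyl side chain (Suzuki), cyclohexene ring (Diels–Alder with methacrolein), sulfonate link to the coumarin B alkenyl fragment, oxidation to the acid, decarboxylative alkenyl transfer to C6′, O-methylation.
- Enabling feature: the oxygen on C7 of coumarin A is ortho to the C6–C1′ bond, so O7, C7, C6, C1′ and C6′ form a five-atom path. An (E)-ethenesulfonate on that oxygen holds its alkenyl carbon over C6′ through a seven-membered transition state, on the face syn to coumarin A, and then leaves as sulfite, returning the phenol that becomes the methoxy group.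
- Stereochemistry: C1′ from the catalyst-controlled endo Diels–Alder; C6′ from tethered syn delivery in the key step (the carboxyl-bearing centre is planarised there); the E alkene from the E-sulfonyl fluoride and the addition–fragmentation.

Key step: step 11

Remark: the sense of induction of the oxazaborolidinium catalyst in step 5 is assigned by analogy with other α-substituted acroleins; if the adduct proves to be the antipode, the (R)-catalyst is used and nothing else changes.

Step 1
Reactants: 1 4-bromobenzene-1,3-diol; 2 DL-malic acid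
Product: 4 6-bromo-7-hydroxy-2H-chromen-2-one, via formylacetic acid 3 (not isolated)
Conditions: conc. H2SO4, 100–120 °C; poured onto ice
Reagents that add atoms: none
Why: von Pechmann condensation: in hot sulfuric acid 2 loses CO and water to give formylacetic acid 3, which is attacked by C6 of 1 (para to one hydroxyl, ortho to the other, the position between the hydroxyls being hindered) and lactonises, so that bromine ends at C6 and the free hydroxyl at C7 of the coumarin.

Step 2
Reactants: 5 2-methylbut-1-en-3-yne; 6 pinacolborane
Product: 7 (E)-4,4,5,5-tetramethyl-2-(3-methylbuta-1,3-dien-1-yl)-1,3,2-dioxaborolane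
Conditions: Cp2Zr(H)Cl (5 mol %), Et3N (10 mol %), neat, 60 °C
Reagents that add atoms: none
Why: Zirconium-catalysed hydroboration of a terminal alkyne (hydrozirconation, then transfer of the alkenyl group to boron) is syn and places boron on the terminal carbon, giving the E-dienylboronate while the 1,1-disubstituted alkene is left alone.

Step 3
Reactants: 4 6-bromo-7-hydroxy-2H-chromen-2-one; 7 (E)-dienylboronate
Product: 8 7-hydroxy-6-[(1E)-3-methylbuta-1,3-dien-1-yl]-2H-chromen-2-one
Conditions: Pd(dppf)Cl2 (3 mol %), K2CO3, 1,4-dioxane/H2O, 80 °C; then dilute HCl to pH 3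
Reagents that add atoms: none
Why: Suzuki–Miyaura coupling of the aryl bromide with the alkenylboronate proceeds with retention of the E geometry, and the free phenol is carried as its phenoxide; acidification recloses any lactone opened by the base.

Step 4
Reactants: 8 7-hydroxy-6-[(1E)-3-methylbuta-1,3-dien-1-yl]-2H-chromen-2-one
Product: 9 7-[tert-butyl(dimethyl)silyloxy]-6-[(1E)-3-methylbuta-1,3-dien-1-yl]-2H-chromen-2-one
Conditions: TBSCl, imidazole, DMF, 0 °C to rt
Reagents that add atoms: tert-butyl(chloro)dimethylsilane, CC(C)(C)[Si](C)(C)Cl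
Why: Standard silylation of the phenol removes the acidic OH that would quench the cationic Lewis acid of step 5 or add to the diene, and provides the aryl silyl ether required for the later sulfur–fluoride exchange.

Step 5
Reactants: 9 silyl-protected dienylcoumarin; 10 methacrolein (2-methylprop-2-enal)
Product: 11 (1S,2S)-2-[7-[tert-butyl(dimethyl)silyloxy]-2-oxo-2H-chromen-6-yl]-1,4-dimethylcyclohex-3-ene-1-carbaldehyde (formyl cis to the aryl group)
Conditions: (S)-3,3-diphenyl-1-(2-methylphenyl)tetrahydropyrrolo[1,2-c][1,3,2]oxazaborole activated with Tf2NH (20 mol %), CH2Cl2, −78 to −40 °C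
Reagents that add atoms: none
Why: Enantioselective Diels–Alder reaction with a chiral cationic oxazaborolidine: the 1-aryl and 3-methyl groups of the diene both direct the formyl-bearing carbon next to the aryl-bearing carbon (ortho and para rules), the activated formyl group takes the endo position (cis to the aryl group), and the catalyst blocks one face of the bound s-trans enal, which fixes both stereocentres; any exo isomer, which would lead to the antipode after step 11, is removed by chromatography here.

Step 6
Reactants: 12 7-hydroxy-2H-chromen-2-one (umbelliferone)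
Product: 13 7-hydroxy-8-iodo-2H-chromen-2-one
Conditions: I2, KI, 20% aq. NH3, 0 °C to rt; then dilute H2SO4
Reagents that add atoms: iodine, II
Why: Electrophilic aromatic iodination of the phenoxide goes ortho to the hydroxyl at C8, the position activated by both ring oxygens, which is the usual site for umbelliferone under these conditions.

Step 7
Reactants: 13 7-hydroxy-8-iodo-2H-chromen-2-one
Product: 14 8-iodo-7-methoxy-2H-chromen-2-one
Conditions: MeI, K2CO3, acetone, reflux
Reagents that add atoms: iodomethane, CI
Why: Williamson ether synthesis on the acidic phenol.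

Step 8
Reactants: 14 8-iodo-7-methoxy-2H-chromen-2-one; 15 ethenesulfonyl fluoride
Product: 16 (E)-2-(7-methoxy-2-oxo-2H-chromen-8-yl)ethenesulfonyl fluoride
Conditions: Pd(OAc)2 (5 mol %), AgO2CCF3 (1.2 equiv), acetone, 60 °C
Reagents that add atoms: none
Why: Mizoroki–Heck reaction of the aryl iodide with ethenesulfonyl fluoride under silver-assisted (cationic palladium) conditions: the aryl group adds to the unsubstituted alkene terminus and syn β-hydride elimination gives the E isomer, the S–F bond being inert to palladium.

Step 9
Reactants: 11 Diels–Alder aldehyde; 16 (E)-ethenesulfonyl fluoride of coumarin B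
Product: 17 6-[(1S,6S)-6-formyl-3,6-dimethylcyclohex-2-en-1-yl]-2-oxo-2H-chromen-7-yl (E)-2-(7-methoxy-2-oxo-2H-chromen-8-yl)ethenesulfonate
Conditions: DBU (20 mol %), MeCN, rt
Reagents that add atoms: none
Why: Sulfur–fluoride exchange (SuFEx): DBU activates the aryl silyl ether and the aryloxide displaces fluoride at sulfur with formation of the strong Si–F bond, which links the two coumarin halves through the sulfonate that will deliver the alkenyl group; the β-aryl group slows conjugate addition.

Step 10
Reactants: 17 sulfonate-linked aldehyde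
Product: 18 (1S,2S)-2-[7-({[(E)-2-(7-methoxy-2-oxo-2H-chromen-8-yl)ethenyl]sulfonyl}oxy)-2-oxo-2H-chromen-6-yl]-1,4-dimethylcyclohex-3-ene-1-carboxylic acid
Conditions: NaClO2, NaH2PO4, 2-methylbut-2-ene, t-BuOH/H2O, 0 °C to rt
Reagents that add atoms: sodium chlorite NaClO2, [Na+].[O-]Cl=O
Why: Pinnick oxidation turns the non-enolisable aldehyde into the carboxylic acid with chlorous acid made in the flask, 2-methylbut-2-ene trapping hypochlorous acid so that the alkenes, the sulfonate and the lactones are left intact.

Step 11
Reactants: 18 sulfonate-linked carboxylic acid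
Product: 20 7-hydroxy-6-[(1R,6R)-6-[(E)-2-(7-methoxy-2-oxo-2H-chromen-8-yl)ethenyl]-3,6-dimethylcyclohex-2-en-1-yl]-2H-chromen-2-one, via potassium sulfite half-ester 19 (not isolated)
Conditions: [Ir(dF(CF3)ppy)2(dtbbpy)]PF6 (2 mol %), K2HPO4 (1.2 equiv), degassed DMF (0.005 M), 450 nm LEDs, 25 °C; then aq. NH4Cl
Reagents that add atoms: none
Why: Proposed new method: the excited trivalent iridium photocatalyst oxidises the carboxylate, loss of CO2 leaves a planar tertiary radical at C6′, and this adds 7-exo-trig to the sulfonyl-bearing alkene carbon of the tethered ethenesulfonate to give a benzylic radical stabilised by coumarin B; β-scission of the C–S bond then forms the C6′–CH=CH bond as the E alkene and releases an aryloxysulfonyl radical, which the divalent iridium species reduces to sulfite half-ester 19, closing the catalytic cycle. The closest known reaction type is the photoredox decarboxylative alkenylation of carboxylic acids with alkenyl sulfones (radical addition, then β-sulfonyl fragmentation), made intramolecular here in the manner of a radical Smiles-type group transfer from a sulfonate; the only ring closed is the transient seven-membered ring (C6′, C1′, C6 and C7 of coumarin A, O, S, alkenyl carbon), and it opens again in the same event. The new quaternary stereocentre C6′ is controlled by the resident C1′ stereocentre through the tether: allylic 1,2-strain with the C6′ methyl group holds the aryl group pseudoaxial, and the two-atom O–S link from its C7 oxygen can reach only the face of C6′ syn to the aryl group, so the alkenyl group arrives cis to coumarin A, the opposite of the anti attack expected for an untethered acceptor. Attack at the sulfonyl-bearing carbon is secured by formation of the benzylic radical and by the electron-poor alkene matched to the nucleophilic tertiary radical, and the E geometry by fragmentation through the conformer with coumarin B anti to the quaternary carbon. High dilution suppresses intermolecular addition, and the configuration at the carboxyl-bearing carbon of 18 plays no part because that centre is planarised.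

Step 12
Reactants: 20 7-hydroxy coupling product
Product: 21 7-methoxy-6-[(1R,6R)-6-[(E)-2-(7-methoxy-2-oxo-2H-chromen-8-yl)ethenyl]-3,6-dimethylcyclohex-2-en-1-yl]-2H-chromen-2-one (CNP0287121.3)
Conditions: MeI, K2CO3, acetone, rt
Reagents that add atoms: iodomethane, CI
Why: Williamson methylation of the liberated 7-hydroxyl restores the methoxy group of coumarin A; no stereocentre or alkene is touched under these mild basic conditions.

**Compound list**
1 | 4-bromobenzene-1,3-diol | Oc1ccc(Br)c(O)c1 | starting material
2 | DL-malic acid | OC(CC(=O)O)C(=O)O | starting material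
3 | formylacetic acid (3-oxopropanoic acid) | O=CCC(=O)O | intermediate (not isolated)
4 | 6-bromo-7-hydroxy-2H-chromen-2-one | Oc1cc2oc(=O)ccc2cc1Br | intermediate
5 | 2-methylbut-1-en-3-yne | C=C(C)C#C | starting material
6 | pinacolborane (4,4,5,5-tetramethyl-1,3,2-dioxaborolane) | CC1(C)OBOC1(C)C | starting material
7 | (E)-4,4,5,5-tetramethyl-2-(3-methylbuta-1,3-dien-1-yl)-1,3,2-dioxaborolane | C=C(C)/C=C/B1OC(C)(C)C(C)(C)O1 | intermediate
8 | 7-hydroxy-6-[(1E)-3-methylbuta-1,3-dien-1-yl]-2H-chromen-2-one | C=C(C)/C=C/c1cc2ccc(=O)oc2cc1O | intermediate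
9 | 7-[tert-butyl(dimethyl)silyloxy]-6-[(1E)-3-methylbuta-1,3-dien-1-yl]-2H-chromen-2-one | C=C(C)/C=C/c1cc2ccc(=O)oc2cc1O[Si](C)(C)C(C)(C)C | intermediate
10 | methacrolein (2-methylprop-2-enal) | C=C(C)C=O | starting material
11 | (1S,2S)-2-[7-[tert-butyl(dimethyl)silyloxy]-2-oxo-2H-chromen-6-yl]-1,4-dimethylcyclohex-3-ene-1-carbaldehyde | CC(C)(C)[Si](C)(C)Oc1cc2oc(=O)ccc2cc1[C@@H]1C=C(C)CC[C@]1(C)C=O | intermediate
12 | 7-hydroxy-2H-chromen-2-one (umbelliferone) | Oc1ccc2ccc(=O)oc2c1 | starting material
13 | 7-hydroxy-8-iodo-2H-chromen-2-one | Oc1ccc2ccc(=O)oc2c1I | intermediate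
14 | 8-iodo-7-methoxy-2H-chromen-2-one | COc1ccc2ccc(=O)oc2c1I | intermediate
15 | ethenesulfonyl fluoride | C=CS(=O)(=O)F | starting material
16 | (E)-2-(7-methoxy-2-oxo-2H-chromen-8-yl)ethenesulfonyl fluoride | COc1ccc2ccc(=O)oc2c1/C=C/S(=O)(=O)F | intermediate
17 | 6-[(1S,6S)-6-formyl-3,6-dimethylcyclohex-2-en-1-yl]-2-oxo-2H-chromen-7-yl (E)-2-(7-methoxy-2-oxo-2H-chromen-8-yl)ethenesulfonate | COc1ccc2ccc(=O)oc2c1/C=C/S(=O)(=O)Oc1cc2oc(=O)ccc2cc1[C@@H]1C=C(C)CC[C@]1(C)C=O | intermediate
18 | (1S,2S)-2-[7-({[(E)-2-(7-methoxy-2-oxo-2H-chromen-8-yl)ethenyl]sulfonyl}oxy)-2-oxo-2H-chromen-6-yl]-1,4-dimethylcyclohex-3-ene-1-carboxylic acid | COc1ccc2ccc(=O)oc2c1/C=C/S(=O)(=O)Oc1cc2oc(=O)ccc2cc1[C@@H]1C=C(C)CC[C@]1(C)C(=O)O | intermediate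
19 | potassium 6-[(1R,6R)-6-[(E)-2-(7-methoxy-2-oxo-2H-chromen-8-yl)ethenyl]-3,6-dimethylcyclohex-2-en-1-yl]-2-oxo-2H-chromen-7-yl sulfite | [K+].[O-]S(=O)Oc1cc2oc(=O)ccc2cc1[C@@H]1C=C(C)CC[C@]1(C)/C=C/c1c(OC)ccc2ccc(=O)oc12 | intermediate (not isolated)
20 | 7-hydroxy-6-[(1R,6R)-6-[(E)-2-(7-methoxy-2-oxo-2H-chromen-8-yl)ethenyl]-3,6-dimethylcyclohex-2-en-1-yl]-2H-chromen-2-one | Oc1cc2oc(=O)ccc2cc1[C@@H]1C=C(C)CC[C@]1(C)/C=C/c1c(OC)ccc2ccc(=O)oc12 | intermediate
21 | 7-methoxy-6-[(1R,6R)-6-[(E)-2-(7-methoxy-2-oxo-2H-chromen-8-yl)ethenyl]-3,6-dimethylcyclohex-2-en-1-yl]-2H-chromen-2-one | COc1cc2oc(=O)ccc2cc1[C@@H]1C=C(C)CC[C@]1(C)/C=C/c1c(OC)ccc2ccc(=O)oc12 | target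

**Totals**
Total step count: 12. Longest linear sequence: 8 steps (1, 3, 4, 5, 9, 10, 11, 12).

**Steps most likely to fail**

Step 11 (Proposed new method). What may go wrong:
- The tertiary radical may close onto the ring alkene (homoallyl to cyclopropylcarbinyl) and reopen with ring contraction to a benzylic cyclopentenylmethyl radical.
- The seven-membered closure may be slower than hydrogen abstraction from the medium, giving simple decarboxylation.
- The tether may not fully enforce syn delivery.
- The photocatalyst may sensitise E/Z isomerisation or [2+2] reactions of the coumarins.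

Fallback with known chemistry, setting out from 11 and coming back at 21: the quaternary centre is taken from the endo Diels–Alder adduct and the alkene is built from its other end. Desilylative methylation of 11 (CsF, MeI, DMF) should give (1S,2S)-2-(7-methoxy-2-oxo-2H-chromen-6-yl)-1,4-dimethylcyclohex-3-ene-1-carbaldehyde F1. Wittig methylenation (Ph3PCH3Br, KOtBu, THF, 0 °C) should give 6-[(1R,6R)-6-ethenyl-3,6-dimethylcyclohex-2-en-1-yl]-7-methoxy-2H-chromen-2-one F2. A Mizoroki–Heck reaction of F2 with 14 (Pd(OAc)2, P(o-tol)3, Et3N, DMF, 90 °C) should then give 21; the vinyl group on a quaternary carbon has no competing β-hydrogen, so the E isomer is expected.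

Step 5. What may go wrong:
- The Lewis-basic lactone carbonyl may bind the catalyst and stall turnover.
- Endo or facial selectivity may be insufficient; an exo adduct formed on the same dienophile face carries the opposite C1′ configuration.
- The acid may polymerise the diene or cleave the silyl ether.

Fallback, setting out from 9 and coming back at 11: asymmetric catalysis is replaced by resolution. A Diels–Alder reaction of 9 with 10 promoted by BF3·OEt2 (CH2Cl2, −78 °C) should give the racemic endo adduct. The enantiomers are separated by preparative chromatography on a chiral stationary phase, which gives 11 and the unwanted (1R,2R)-2-[7-[tert-butyl(dimethyl)silyloxy]-2-oxo-2H-chromen-6-yl]-1,4-dimethylcyclohex-3-ene-1-carbaldehyde F3.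

Step 9. What may go wrong:
- The aryloxide may add to the β-carbon of the ethenesulfonyl fluoride instead of substituting at sulfur.
- The alkene geometry may be lost under the basic conditions.

Fallback, setting out from 11 and coming back at 17: the sulfonate is placed on fragment 1 first and the aryl–alkenyl bond is made afterwards, which also makes step 8 unnecessary. Desilylation of 11 (Bu4NF, AcOH, THF, 0 °C) should give (1S,2S)-2-(7-hydroxy-2-oxo-2H-chromen-6-yl)-1,4-dimethylcyclohex-3-ene-1-carbaldehyde F4. Sulfonylation with 2-chloroethanesulfonyl chloride and Et3N (CH2Cl2, 0 °C), with loss of HCl from the chloroethyl group in the flask, should give 6-[(1S,6S)-6-formyl-3,6-dimethylcyclohex-2-en-1-yl]-2-oxo-2H-chromen-7-yl ethenesulfonate F5. A Mizoroki–Heck reaction of F5 with 14 (Pd(OAc)2, P(o-tol)3, Et3N, DMF, 80 °C) should give 17.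

**Further compounds**
F1 | step 11 | (1S,2S)-2-(7-methoxy-2-oxo-2H-chromen-6-yl)-1,4-dimethylcyclohex-3-ene-1-carbaldehyde | COc1cc2oc(=O)ccc2cc1[C@@H]1C=C(C)CC[C@]1(C)C=O
F2 | step 11 | 6-[(1R,6R)-6-ethenyl-3,6-dimethylcyclohex-2-en-1-yl]-7-methoxy-2H-chromen-2-one | COc1cc2oc(=O)ccc2cc1[C@@H]1C=C(C)CC[C@]1(C)C=C
F3 | step 5 | (1R,2R)-2-[7-[tert-butyl(dimethyl)silyloxy]-2-oxo-2H-chromen-6-yl]-1,4-dimethylcyclohex-3-ene-1-carbaldehyde | CC(C)(C)[Si](C)(C)Oc1cc2oc(=O)ccc2cc1[C@H]1C=C(C)CC[C@@]1(C)C=O
F4 | step 9 | (1S,2S)-2-(7-hydroxy-2-oxo-2H-chromen-6-yl)-1,4-dimethylcyclohex-3-ene-1-carbaldehyde | Oc1cc2oc(=O)ccc2cc1[C@@H]1C=C(C)CC[C@]1(C)C=O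
F5 | step 9 | 6-[(1S,6S)-6-formyl-3,6-dimethylcyclohex-2-en-1-yl]-2-oxo-2H-chromen-7-yl ethenesulfonate | C=CS(=O)(=O)Oc1cc2oc(=O)ccc2cc1[C@@H]1C=C(C)CC[C@]1(C)C=O
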